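**Retrosynthetic overview**

- Last disconnection: the C7–CH2–C3' methylene bridge is cut into the acylphloroglucinol-type dihydrobenzofuran, a CH2 iminium unit and 6-ethyl-4-hydroxy-5-methyl-2-pyrone; the pyrone ring is built separately from pentan-3-one and malonyl dichloride.
- The C5 acetyl group goes back to directed lithiation between methoxymethoxy groups at C4 and C6.
- Feature on which the plan rests: in the dihydrofuran ring (O1–C2–C3–C3a–C7a) the C2–C3 bond joins a benzylic CH2 (C3) to a carbon (C2) that is both bound to O1 and allylic, so C2–H is the most hydridic C–H five atoms from a carbene placed at C3.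
- Key disconnection C2–C3: enantioselective 1,5 C–H insertion of an aryl rhodium carbenoid made from the hydrazone of a 2-(alkenyloxy)benzaldehyde (from 2,4,6-trihydroxybenzaldehyde and an allylic alcohol from methallyl alcohol and prenyl bromide). The phenols carry silyl ethers at this stage, because an ortho OCH2O acetal would put a second C–H at the same 1,5-distance; they are exchanged for methoxymethyl ethers afterwards.
- Ring order: the benzene ring is bought, the dihydrofuran ring is closed in the key step (sets (R)-C2), the pyrone ring is made on its own and attached last.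

Key step: step 5

Assumption: Rh2(S-PTAD)4 is taken to select the hydrogen that leads to (R)-C2; should the sense of induction prove opposite, Rh2(R-PTAD)4 is used with no other change.

**Step 1**
Reactants: 1 2-methylprop-2-en-1-ol; 2 1-bromo-3-methylbut-2-ene
Product: 4 6-methyl-2-methylidenehept-5-en-1-ol, via dilithiated methallyl alcohol 3 (not isolated)
Conditions: n-BuLi (2.2 equiv), TMEDA, Et2O, 0 °C to rt; then 2, −78 °C to rt; H2O
Reagents that add atoms: none
Why: Alkoxide-directed allylic lithiation gives dianion 3, whose carbanion carbon displaces bromide at the primary carbon of 2 (SN2 alkylation), the dimethyl-substituted terminus being too hindered for the SN2′ course.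

**Step 2**
Reactants: 5 2,4,6-trihydroxybenzaldehyde
Product: 6 2-hydroxy-4,6-bis(triisopropylsilyloxy)benzaldehyde
Conditions: i-Pr3SiCl (2.1 equiv), imidazole, DMF, 0 °C to rt
Reagents that add atoms: chlorotriisopropylsilane, CC(C)[Si](Cl)(C(C)C)C(C)C
Why: Phenol silylation with a silyl chloride and imidazole should take the 4-hydroxyl and one ortho hydroxyl while the other ortho hydroxyl is held back by its hydrogen bond to the formyl oxygen, and the silyl ethers carry no C–H bond five atoms from the future carbenoid carbon.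

**Step 3**
Reactants: 6 2-hydroxy-4,6-bis(triisopropylsilyloxy)benzaldehyde; 4 6-methyl-2-methylidenehept-5-en-1-ol
Product: 7 2-[(6-methyl-2-methylidenehept-5-en-1-yl)oxy]-4,6-bis(triisopropylsilyloxy)benzaldehyde
Conditions: PPh3, DIAD, THF, 0 °C to rt
Reagents that add atoms: none
Why: Mitsunobu etherification of the acidic chelated phenol with the primary allylic alcohol runs under neutral conditions that spare the aryl silyl ethers, and an SN2′ course would give the same ether because both allylic termini are CH2 groups.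

**Step 4**
Reactants: 7 2-[(6-methyl-2-methylidenehept-5-en-1-yl)oxy]-4,6-bis(triisopropylsilyloxy)benzaldehyde
Product: 8 (E)-{2-[(6-methyl-2-methylidenehept-5-en-1-yl)oxy]-4,6-bis(triisopropylsilyloxy)benzylidene}hydrazine
Conditions: N2H4·H2O (10 equiv), EtOH/THF, rt, argon
Reagents that add atoms: hydrazine (as hydrate), NN
Why: Condensation of the aldehyde with excess hydrazine should give the N-unsubstituted hydrazone as the more stable E isomer, the excess suppressing azine formation and the inert atmosphere preventing diimide reduction of the alkenes.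

**Step 5**
Reactants: 8 (E)-{2-[(6-methyl-2-methylidenehept-5-en-1-yl)oxy]-4,6-bis(triisopropylsilyloxy)benzylidene}hydrazine
Product: 10 (R)-2-(6-methylhepta-1,5-dien-2-yl)-4,6-bis(triisopropylsilyloxy)-2,3-dihydrobenzofuran, via aryldiazomethane 9 (not isolated)
Conditions: MnO2 (8 equiv), CH2Cl2, 0 °C, filtration under argon; cold filtrate added over 2 h to Rh2(S-PTAD)4 (1 mol %), 4 Å molecular sieves, CH2Cl2, −40 to 0 °C
Reagents that add atoms: none
Why: Proposed new method: MnO2 dehydrogenates the hydrazone to aryldiazomethane 9, which Rh2(S-PTAD)4 (a dirhodium tetracarboxylate of divalent rhodium) converts with loss of N2 into an electron-rich carbenoid at the future C3; hydride-like transfer from the OCH2 group and C–C bond formation then pass through a five-membered transition state, the positive charge developing at C2 being stabilised by O1 and by the adjacent alkene. The closest known reaction type is the dirhodium-catalysed enantioselective 1,5 C–H insertion of donor/donor carbenoids, generated from MnO2-oxidised ketone hydrazones, into ether C–H bonds to give 2,3-dihydrobenzofurans; new here is a carbenoid carbon that bears hydrogen in place of a second donor group. The dihydrofuran ring is closed by this 1,5-insertion, which forms C2–C3 (ring atoms C3, C3a, C7a, O1, C2). C2 is the only new stereocentre and is set under catalyst control, the chiral carboxylate ligands choosing one of the two enantiotopic hydrogens of the OCH2 group, and C3 ends as CH2 so that no cis/trans question arises. The insertion must outrun cyclopropanation of the neighbouring 1,1-disubstituted alkene, intramolecular dipolar cycloaddition of the diazo group onto that alkene and azine formation; the doubly activated (allylic and O-bound) C–H bond at the 1,5-position, the cold slow addition that keeps the diazo concentration low and the two ortho substituents that shield the carbenoid from a second diazo molecule should secure this. Silyl ethers are used because an ortho methoxymethyl ether would place a second, acetal-type C–H bond at the same 1,5-distance.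

**Step 6**
Reactants: 10 (R)-2-(6-methylhepta-1,5-dien-2-yl)-4,6-bis(triisopropylsilyloxy)-2,3-dihydrobenzofuran
Product: 11 (R)-2-(6-methylhepta-1,5-dien-2-yl)-2,3-dihydrobenzofuran-4,6-diol
Conditions: Bu4NF (2.2 equiv), AcOH (2.2 equiv), THF, 0 °C
Reagents that add atoms: none
Why: Fluoride-induced cleavage of the aryl silyl ethers, buffered with acetic acid so that the electron-rich phenolate is never free, should leave the allylic aryl ether stereocentre and both alkenes untouched.

**Step 7**
Reactants: 11 (R)-2-(6-methylhepta-1,5-dien-2-yl)-2,3-dihydrobenzofuran-4,6-diol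
Product: 12 (R)-4,6-bis(methoxymethoxy)-2-(6-methylhepta-1,5-dien-2-yl)-2,3-dihydrobenzofuran
Conditions: MeOCH2Cl (3 equiv), i-Pr2NEt, CH2Cl2, 0 °C to rt
Reagents that add atoms: chloromethyl methyl ether, COCCl
Why: O-Alkylation of both phenols with chloromethyl methyl ether and a hindered amine base installs the two acetal ethers that will direct the metalation.

**Step 8**
Reactants: 12 (R)-4,6-bis(methoxymethoxy)-2-(6-methylhepta-1,5-dien-2-yl)-2,3-dihydrobenzofuran
Product: 14 1-[(R)-4,6-bis(methoxymethoxy)-2-(6-methylhepta-1,5-dien-2-yl)-2,3-dihydrobenzofuran-5-yl]ethan-1-one, via C5 aryllithium 13 (not isolated)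
Conditions: n-BuLi (1.2 equiv), THF, 0 °C, 1 h; then MeC(O)N(OMe)Me, −78 to 0 °C; H2O
Reagents that add atoms: N-methoxy-N-methylacetamide, CC(=O)N(C)OC
Why: Directed ortho-metalation should take place at C5, the only position flanked by two chelating methoxymethoxy groups (the C4 acetal is turned toward C5 by the adjacent ring CH2), and the aryllithium is acylated in a Weinreb ketone synthesis whose chelated tetrahedral adduct prevents over-addition.

**Step 9**
Reactants: 14 1-[(R)-4,6-bis(methoxymethoxy)-2-(6-methylhepta-1,5-dien-2-yl)-2,3-dihydrobenzofuran-5-yl]ethan-1-one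
Product: 15 1-[(R)-4,6-dihydroxy-2-(6-methylhepta-1,5-dien-2-yl)-2,3-dihydrobenzofuran-5-yl]ethan-1-one
Conditions: 2 M aq HCl, MeOH/THF, rt to 40 °C
Reagents that add atoms: none
Why: Acid-catalysed acetal exchange with methanol removes both methoxymethyl groups, which are unusually labile ortho to the acyl group, under conditions mild enough for the trisubstituted alkene and the allylic aryl ether.

**Step 10**
Reactants: 16 pentan-3-one
Product: 17 3-(trimethylsilyloxy)pent-2-ene (E/Z mixture)
Conditions: Me3SiOTf, Et3N, Et2O, 0 °C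
Reagents that add atoms: trimethylsilyl trifluoromethanesulfonate, C[Si](C)(C)OS(=O)(=O)C(F)(F)F
Why: Soft enolisation of the symmetrical ketone with the silyl triflate and triethylamine gives the silyl enol ether, whose double-bond geometry is lost in the aromatic pyrone.

**Step 11**
Reactants: 17 3-(trimethylsilyloxy)pent-2-ene; 18 malonyl dichloride
Product: 19 6-ethyl-4-hydroxy-5-methyl-2H-pyran-2-one
Conditions: Et2O, −78 °C to rt
Reagents that add atoms: none
Why: C-Acylation of the silyl enol ether by one acid chloride group followed by O-acylation of the resulting enol by the second closes the 4-hydroxy-2-pyrone ring (silyl enol ether/malonyl dichloride pyrone annulation).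

**Step 12**
Reactants: 19 6-ethyl-4-hydroxy-5-methyl-2H-pyran-2-one; 15 1-[(R)-4,6-dihydroxy-2-(6-methylhepta-1,5-dien-2-yl)-2,3-dihydrobenzofuran-5-yl]ethan-1-one
Product: 22 3-{[(R)-5-acetyl-4,6-dihydroxy-2-(6-methylhepta-1,5-dien-2-yl)-2,3-dihydrobenzofuran-7-yl]methyl}-6-ethyl-4-hydroxy-5-methyl-2H-pyran-2-one, via pyrone Mannich base 20 (not isolated), via methylidene pyrandione 21 (not isolated)
Conditions: 19, [Me2N=CH2]I (1.0 equiv), CH2Cl2, rt, 30 min; then 15, rt to 40 °C
Reagents that add atoms: N,N-dimethylmethyleneiminium iodide, C=[N+](C)C.[I-]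
Why: Mannich aminomethylation of the pyrone at C3 and loss of dimethylamine give the Michael acceptor 21, which should be trapped by C7 of 15, the only unsubstituted and strongly nucleophilic ring carbon (three-component Mannich/Michael methylene bridging of an acylphloroglucinol with a 4-hydroxypyrone).

**Compound list**

1 | 2-methylprop-2-en-1-ol | C=C(C)CO | starting material
2 | 1-bromo-3-methylbut-2-ene | CC(C)=CCBr | starting material
3 | lithium 2-(lithiomethyl)prop-2-en-1-olate | [Li]CC(=C)CO[Li] | intermediate
4 | 6-methyl-2-methylidenehept-5-en-1-ol | C=C(CO)CCC=C(C)C | intermediate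
5 | 2,4,6-trihydroxybenzaldehyde | O=Cc1c(O)cc(O)cc1O | starting material
6 | 2-hydroxy-4,6-bis(triisopropylsilyloxy)benzaldehyde | O=Cc1c(O)cc(O[Si](C(C)C)(C(C)C)C(C)C)cc1O[Si](C(C)C)(C(C)C)C(C)C | intermediate
7 | 2-[(6-methyl-2-methylidenehept-5-en-1-yl)oxy]-4,6-bis(triisopropylsilyloxy)benzaldehyde | C=C(CCC=C(C)C)COc1cc(O[Si](C(C)C)(C(C)C)C(C)C)cc(O[Si](C(C)C)(C(C)C)C(C)C)c1C=O | intermediate
8 | (E)-{2-[(6-methyl-2-methylidenehept-5-en-1-yl)oxy]-4,6-bis(triisopropylsilyloxy)benzylidene}hydrazine | C=C(CCC=C(C)C)COc1cc(O[Si](C(C)C)(C(C)C)C(C)C)cc(O[Si](C(C)C)(C(C)C)C(C)C)c1/C=N/N | intermediate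
9 | 2-(diazomethyl)-1-[(6-methyl-2-methylidenehept-5-en-1-yl)oxy]-3,5-bis(triisopropylsilyloxy)benzene | C=C(CCC=C(C)C)COc1cc(O[Si](C(C)C)(C(C)C)C(C)C)cc(O[Si](C(C)C)(C(C)C)C(C)C)c1C=[N+]=[N-] | intermediate
10 | (R)-2-(6-methylhepta-1,5-dien-2-yl)-4,6-bis(triisopropylsilyloxy)-2,3-dihydrobenzofuran | C=C(CCC=C(C)C)[C@H]1Cc2c(O[Si](C(C)C)(C(C)C)C(C)C)cc(O[Si](C(C)C)(C(C)C)C(C)C)cc2O1 | intermediate
11 | (R)-2-(6-methylhepta-1,5-dien-2-yl)-2,3-dihydrobenzofuran-4,6-diol | C=C(CCC=C(C)C)[C@H]1Cc2c(O)cc(O)cc2O1 | intermediate
12 | (R)-4,6-bis(methoxymethoxy)-2-(6-methylhepta-1,5-dien-2-yl)-2,3-dihydrobenzofuran | C=C(CCC=C(C)C)[C@H]1Cc2c(OCOC)cc(OCOC)cc2O1 | intermediate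
13 | (R)-5-lithio-4,6-bis(methoxymethoxy)-2-(6-methylhepta-1,5-dien-2-yl)-2,3-dihydrobenzofuran | C=C(CCC=C(C)C)[C@H]1Cc2c(OCOC)c([Li])c(OCOC)cc2O1 | intermediate
14 | 1-[(R)-4,6-bis(methoxymethoxy)-2-(6-methylhepta-1,5-dien-2-yl)-2,3-dihydrobenzofuran-5-yl]ethan-1-one | C=C(CCC=C(C)C)[C@H]1Cc2c(OCOC)c(C(C)=O)c(OCOC)cc2O1 | intermediate
15 | 1-[(R)-4,6-dihydroxy-2-(6-methylhepta-1,5-dien-2-yl)-2,3-dihydrobenzofuran-5-yl]ethan-1-one | C=C(CCC=C(C)C)[C@H]1Cc2c(O)c(C(C)=O)c(O)cc2O1 | intermediate
16 | pentan-3-one | CCC(=O)CC | starting material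
17 | 3-(trimethylsilyloxy)pent-2-ene (E/Z mixture) | CC=C(CC)O[Si](C)(C)C | intermediate
18 | malonyl dichloride | O=C(Cl)CC(=O)Cl | starting material
19 | 6-ethyl-4-hydroxy-5-methyl-2H-pyran-2-one | CCc1oc(=O)cc(O)c1C | intermediate
20 | 3-[(dimethylamino)methyl]-6-ethyl-4-hydroxy-5-methyl-2H-pyran-2-one | CCc1oc(=O)c(CN(C)C)c(O)c1C | intermediate
21 | 6-ethyl-5-methyl-3-methylidene-2H-pyran-2,4(3H)-dione | CCC1=C(C)C(=O)C(=C)C(=O)O1 | intermediate
22 | 3-{[(R)-5-acetyl-4,6-dihydroxy-2-(6-methylhepta-1,5-dien-2-yl)-2,3-dihydrobenzofuran-7-yl]methyl}-6-ethyl-4-hydroxy-5-methyl-2H-pyran-2-one | C=C(CCC=C(C)C)[C@H]1Cc2c(O)c(C(C)=O)c(O)c(Cc3c(O)c(C)c(CC)oc3=O)c2O1 | target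

**Step count**

Total: 12 steps. Longest linear sequence: 9 steps (steps 1, 3, 4, 5, 6, 7, 8, 9, 12 from 2-methylprop-2-en-1-ol; the line from 2,4,6-trihydroxybenzaldehyde through steps 2 to 9 and 12 is equally long).

**Steps most likely to fail**

1. Step 5 (proposed new method). The hydrogen-bearing carbenoid may be diverted before it inserts: by cyclopropanation of the adjacent alkene, by dipolar cycloaddition of the diazo group onto that alkene before the catalyst is reached, or by azine formation. Discrimination between the two enantiotopic hydrogens may also be weak with two bulky ortho substituents. The fallback uses known chemistry, sets out from salicylaldehyde 6 and comes back at 10.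
   - Pinnick oxidation (NaClO2, NaH2PO4, 2-methylbut-2-ene, t-BuOH/H2O) should give 2-hydroxy-4,6-bis(triisopropylsilyloxy)benzoic acid F1.
   - Protodecarboxylation (Ag2CO3 cat., AcOH, DMSO, 120 °C) should give 3,5-bis(triisopropylsilyloxy)phenol F2.
   - Iodination with N-iodosuccinimide (CH2Cl2, −20 °C) should go next to the hydroxyl, because the carbon between the two silyl ethers is shielded, and give 2-iodo-3,5-bis(triisopropylsilyloxy)phenol F3.
   - F3 and commercial myrcene (C=CC(=C)CCC=C(C)C) are joined by the enantioselective Heck/Tsuji–Trost heteroannulation of o-halophenols with 1,3-dienes (Pd2(dba)3 as source of zerovalent palladium, chiral monophosphine, K2CO3, 80 °C). The arylpalladium adds to the CH2 end of the monosubstituted vinyl group and the phenoxide closes the ring on the allyl terminus next to the new benzylic CH2, which should give 10 with C2 set by the ligand. Any residual minor enantiomer would be removed by chromatography on a chiral phase.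

2. Step 8. Deprotonation may occur at C7, between the C6 acetal and the ring oxygen, instead of at C5; the amide electrophile may also be enolised by the hindered aryllithium. The fallback sets out from 12 and comes back at 15.
   - 12 is treated with n-BuLi (THF, 0 °C) to give (R)-7-lithio-4,6-bis(methoxymethoxy)-2-(6-methylhepta-1,5-dien-2-yl)-2,3-dihydrobenzofuran F4, which is capped with Me3SiCl as [(R)-4,6-bis(methoxymethoxy)-2-(6-methylhepta-1,5-dien-2-yl)-2,3-dihydrobenzofuran-7-yl]trimethylsilane F5.
   - A second metalation can then only occur at C5 and gives the C5 aryllithium of the silane F6, which is acylated with N-methoxy-N-methylacetamide to 1-[(R)-4,6-bis(methoxymethoxy)-2-(6-methylhepta-1,5-dien-2-yl)-7-(trimethylsilyl)-2,3-dihydrobenzofuran-5-yl]ethan-1-one F7.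
   - HCl in MeOH should then remove both acetals and, by ipso protonation of the electron-rich ring, the silyl group, which leads to 15.

3. Step 12. The activated pyrone may condense with a second pyrone molecule to the symmetrical methylene-bis-pyrone, and O-alkylation of the phenols may compete with attack through C7. The fallback reverses the roles of the partners; it sets out from 15 (with 19) and comes back at 22.
   - 15 is aminomethylated at its only free ring carbon with [Me2N=CH2]I (CH2Cl2, rt) to 1-[(R)-7-[(dimethylamino)methyl]-4,6-dihydroxy-2-(6-methylhepta-1,5-dien-2-yl)-2,3-dihydrobenzofuran-5-yl]ethan-1-one F8.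
   - Heating F8 with an excess of the inexpensive pyrone 19 (dioxane, 90 °C) should expel dimethylamine and form the ortho-quinone methide (R)-5-acetyl-4-hydroxy-7-methylidene-2-(6-methylhepta-1,5-dien-2-yl)-2,3-dihydrobenzofuran-6(7H)-one F9, which is captured at its exocyclic CH2 by C3 of 19 to give 22.

**Further compounds**

F1 | step 5 | 2-hydroxy-4,6-bis(triisopropylsilyloxy)benzoic acid | O=C(O)c1c(O)cc(O[Si](C(C)C)(C(C)C)C(C)C)cc1O[Si](C(C)C)(C(C)C)C(C)C
F2 | step 5 | 3,5-bis(triisopropylsilyloxy)phenol | Oc1cc(O[Si](C(C)C)(C(C)C)C(C)C)cc(O[Si](C(C)C)(C(C)C)C(C)C)c1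
F3 | step 5 | 2-iodo-3,5-bis(triisopropylsilyloxy)phenol | Oc1cc(O[Si](C(C)C)(C(C)C)C(C)C)cc(O[Si](C(C)C)(C(C)C)C(C)C)c1I
F4 | step 8 | (R)-7-lithio-4,6-bis(methoxymethoxy)-2-(6-methylhepta-1,5-dien-2-yl)-2,3-dihydrobenzofuran | C=C(CCC=C(C)C)[C@H]1Cc2c(OCOC)cc(OCOC)c([Li])c2O1
F5 | step 8 | [(R)-4,6-bis(methoxymethoxy)-2-(6-methylhepta-1,5-dien-2-yl)-2,3-dihydrobenzofuran-7-yl]trimethylsilane | C=C(CCC=C(C)C)[C@H]1Cc2c(OCOC)cc(OCOC)c([Si](C)(C)C)c2O1
F6 | step 8 | [(R)-5-lithio-4,6-bis(methoxymethoxy)-2-(6-methylhepta-1,5-dien-2-yl)-2,3-dihydrobenzofuran-7-yl]trimethylsilane | C=C(CCC=C(C)C)[C@H]1Cc2c(OCOC)c([Li])c(OCOC)c([Si](C)(C)C)c2O1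
F7 | step 8 | 1-[(R)-4,6-bis(methoxymethoxy)-2-(6-methylhepta-1,5-dien-2-yl)-7-(trimethylsilyl)-2,3-dihydrobenzofuran-5-yl]ethan-1-one | C=C(CCC=C(C)C)[C@H]1Cc2c(OCOC)c(C(C)=O)c(OCOC)c([Si](C)(C)C)c2O1
F8 | step 12 | 1-[(R)-7-[(dimethylamino)methyl]-4,6-dihydroxy-2-(6-methylhepta-1,5-dien-2-yl)-2,3-dihydrobenzofuran-5-yl]ethan-1-one | C=C(CCC=C(C)C)[C@H]1Cc2c(O)c(C(C)=O)c(O)c(CN(C)C)c2O1
F9 | step 12 | (R)-5-acetyl-4-hydroxy-7-methylidene-2-(6-methylhepta-1,5-dien-2-yl)-2,3-dihydrobenzofuran-6(7H)-one | C=C(CCC=C(C)C)[C@H]1CC2=C(O1)C(=C)C(=O)C(C(C)=O)=C2O
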